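## Retrosynthetic overview

1. The target comes from a protected macrocycle by C15‑O desilylation and, last, release of the α‑methylene lactone from its Me2NH adduct.
2. The ten‑membered carbocycle is closed last, at C1=C10, by intramolecular Horner–Wadsworth–Emmons olefination of a C1 aldehyde with a C10 phosphonoacetate.
3. The 8‑angelate is installed by Mitsunobu inversion of the 8S carbinol with angelic acid.
4. Key step: the C7–C8 bond is made by intermolecular Zn‑Barbier allylation of aldehyde 25 (C8–C10, C14) with the 3‑(bromomethyl)butenolide 19 (C1–C7, C11–C13, C15). This creates the α‑methylene‑γ‑butyrolactone and sets C7 and C8.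
5. Butenolide 19 comes from RCM of a 2‑(bromomethyl)acrylate of an (R)‑allylic alcohol, made via Jacobsen HKR (C6) and Evans allylation (C4). Ring order: butenolide, then α‑methylene lactone, then carbocycle.

Assumption: the target is taken as drawn, (4R,6R,7S,8R) in germacrane numbering (C4 bears CH2OH = C15, C6 lactone O, C7 ring fusion, C8 angelate, C10 bears CO2Me, C11=C13 methylene), with 1(10)‑E enoate and Z‑angelate; this numbering is used for positions below. TBS = tert‑butyldimethylsilyl, TBDPS = tert‑butyldiphenylsilyl.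

## Route

Step 1
Reactants: 1 pentane‑1,5‑diol
Product: 2 5‑[(TBS)oxy]pentan‑1‑ol
Conditions: TBSCl (1.0 equiv), imidazole, 1 (3 equiv), THF, 0 °C → rt
Reagents that add atoms: tert‑butyldimethylsilyl chloride, CC(C)(C)[Si](C)(C)Cl
Why: Statistical monosilylation of a cheap symmetrical diol used in excess gives the mono‑ether cleanly.

Step 2
Reactants: 2 5‑[(TBS)oxy]pentan‑1‑ol
Product: 4 5‑[(TBS)oxy]pentanoic acid, via silyloxy aldehyde 3 (not isolated)
Conditions: TEMPO (0.2 equiv), PhI(OAc)2 (2.2 equiv), MeCN/H2O (1:1), rt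
Reagents that add atoms: water, O
Why: TEMPO/BAIB oxidation takes the primary alcohol through the aldehyde hydrate to the acid without touching the silyl ether.

Step 3
Reactants: 4 5‑[(TBS)oxy]pentanoic acid; 5 (4S)‑4‑benzyl‑1,3‑oxazolidin‑2‑one
Product: 7 (4S)‑4‑benzyl‑3‑{5‑[(TBS)oxy]pentanoyl}‑1,3‑oxazolidin‑2‑one, via mixed pivalic anhydride 6 (not isolated)
Conditions: PivCl, Et3N, THF, −20 °C; then 5, LiCl, −20 °C → rt
Reagents that add atoms: none
Why: Mixed‑anhydride N‑acylation of the Evans auxiliary (LiCl/Et3N variant) is a standard, high‑yielding imide synthesis.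

Step 4
Reactants: 7 N‑acyl oxazolidinone; 8 allyl iodide
Product: 10 (4S)‑4‑benzyl‑3‑[(2R)‑2‑{3‑[(TBS)oxy]propyl}pent‑4‑enoyl]‑1,3‑oxazolidin‑2‑one, via sodium Z‑enolate 9 (not isolated)
Conditions: NaHMDS, THF, −78 °C; then 8, −78 → −45 °C
Reagents that add atoms: none
Why: Evans asymmetric alkylation: the chelated Z‑enolate is allylated on the face opposite the benzyl group, setting C4 (R); the allyl carbons become C5–C7.

Step 5
Reactants: 10 allylated imide
Product: 11 (2R)‑2‑{3‑[(TBS)oxy]propyl}pent‑4‑en‑1‑ol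
Conditions: LiBH4, MeOH (2 equiv), THF, 0 °C
Reagents that add atoms: none
Why: Reductive cleavage of the imide gives the C15 primary alcohol without epimerising C4 and returns the auxiliary.

Step 6
Reactants: 11 primary alcohol
Product: 12 (4R)‑4‑{[(TBDPS)oxy]methyl}‑7‑[(TBS)oxy]hept‑1‑ene
Conditions: TBDPSCl, imidazole, CH2Cl2, rt
Reagents that add atoms: tert‑butyldiphenylsilyl chloride, CC(C)(C)[Si](Cl)(c1ccccc1)c1ccccc1
Why: Silylation gives a C15 ether that survives the later selective removal of the C1 TBS ether.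

Step 7
Reactants: 12 terminal alkene
Product: 13 2‑[(2R)‑2‑{[(TBDPS)oxy]methyl}‑5‑[(TBS)oxy]pentyl]oxirane (1:1 epimers at the oxirane carbon)
Conditions: mCPBA, CH2Cl2, 0 °C → rt
Reagents that add atoms: meta‑chloroperoxybenzoic acid, OOC(=O)c1cccc(Cl)c1
Why: Prilezhaev epoxidation of the only alkene; the lack of selectivity at C6 is corrected in step 8.

Step 8
Reactants: 13 epoxide mixture
Product: 14 (2R)‑2‑[(2R)‑2‑{[(TBDPS)oxy]methyl}‑5‑[(TBS)oxy]pentyl]oxirane
Conditions: (R,R)‑(salen)Co(III)OAc (1 mol %), H2O (0.55 equiv), THF, 0 °C → rt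
Reagents that add atoms: none
Why: Jacobsen hydrolytic kinetic resolution: the catalyst antipode that hydrolyses the 2S‑oxirane epimer is used, leaving the 2R‑epoxide (C6 set by reagent control; at most 50 % yield; diol removed by chromatography).

Step 9
Reactants: 14 (R)‑epoxide
Product: 16 (3R,5R)‑5‑{[(TBDPS)oxy]methyl}‑8‑[(TBS)oxy]oct‑1‑en‑3‑ol, via sulfonium betaine 15 (not isolated)
Conditions: Me3S+ I− (4 equiv), n‑BuLi (3.9 equiv), THF, −10 °C; then 14, −10 °C → rt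
Reagents that add atoms: trimethylsulfonium iodide, C[S+](C)C.[I-]
Why: Epoxide‑to‑allylic‑alcohol homologation with dimethylsulfonium methylide: attack at the terminal carbon and elimination of Me2S give the vinyl carbinol with C6 untouched.

Step 10
Reactants: 16 allylic alcohol; 17 2‑(bromomethyl)acrylic acid
Product: 18 (3R,5R)‑5‑{[(TBDPS)oxy]methyl}‑8‑[(TBS)oxy]oct‑1‑en‑3‑yl 2‑(bromomethyl)prop‑2‑enoate
Conditions: DCC, DMAP (5 mol %), CH2Cl2, −20 → 0 °C
Reagents that add atoms: none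
Why: Steglich esterification at low temperature with little DMAP acylates the alcohol faster than the allylic bromide is attacked; C6 is retained.

Step 11
Reactants: 18 diene ester
Product: 19 (5R)‑3‑(bromomethyl)‑5‑[(2R)‑2‑{[(TBDPS)oxy]methyl}‑5‑[(TBS)oxy]pentyl]furan‑2(5H)‑one
Conditions: Grubbs II (5 mol %), CH2Cl2 (5 mM), 40 °C
Reagents that add atoms: none
Why: Ring‑closing metathesis of an allyl acrylate‑type diene to a five‑membered butenolide is driven by loss of ethylene; allylic bromides are tolerated by Ru carbenes.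

Step 12
Reactants: 20 trimethyl phosphonoacetate; 21 allyl bromide
Product: 23 methyl 2‑(dimethoxyphosphoryl)pent‑4‑enoate (racemic), via sodium phosphonoenolate 22 (not isolated)
Conditions: NaH, THF, 0 °C; then 21, 0 °C → rt
Reagents that add atoms: none
Why: C‑alkylation of the stabilised phosphonoacetate anion with a reactive allylic halide builds C9–C10 with the HWE handle in place.

Step 13
Reactants: 23 allyl phosphonoacetate
Product: 25 methyl 2‑(dimethoxyphosphoryl)‑4‑oxobutanoate (racemic), via ozonide 24 (not isolated)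
Conditions: O3, CH2Cl2, −78 °C; then Me2S, −78 °C → rt
Reagents that add atoms: ozone, [O-][O+]=O
Why: Ozonolysis with reductive work‑up cleaves the terminal alkene to the C8 aldehyde; the aldehyde is used crude.

Step 14
Reactants: 19 bromobutenolide; 25 phosphono aldehyde
Product: 27 methyl (4S)‑2‑(dimethoxyphosphoryl)‑4‑hydroxy‑4‑[(2R,3R)‑2‑{(2R)‑2‑{[(TBDPS)oxy]methyl}‑5‑[(TBS)oxy]pentyl}‑4‑methylidene‑5‑oxooxolan‑3‑yl]butanoate (both C10 epimers), via allylzinc bromide 26 (not isolated)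
Conditions: Zn dust (3 equiv), THF/sat. aq NH4Cl (2:1), 0 °C → rt; 25 (1.5 equiv); used without delay
Reagents that add atoms: none
Why: Zn‑Barbier carbonyl allylation: the allylzinc reacts at C7 (SE2′) anti to the C6 side chain, giving the 6,7‑trans lactone, and a closed chair transition state with the aldehyde chain equatorial gives the 7,8‑anti carbinol (8S); the allylic transposition creates the α‑methylene lactone.

Step 15
Reactants: 27 8S alcohol; 28 angelic acid [(2Z)‑2‑methylbut‑2‑enoic acid]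
Product: 30 methyl (4R)‑2‑(dimethoxyphosphoryl)‑4‑{[(2Z)‑2‑methylbut‑2‑enoyl]oxy}‑4‑[(2R,3S)‑2‑{(2R)‑2‑{[(TBDPS)oxy]methyl}‑5‑[(TBS)oxy]pentyl}‑4‑methylidene‑5‑oxooxolan‑3‑yl]butanoate, via oxyphosphonium angelate 29 (not isolated)
Conditions: PPh3, DIAD (betaine preformed), 28 (3 equiv), toluene, 0 °C → rt
Reagents that add atoms: none
Why: Mitsunobu esterification: SN2 displacement of the oxyphosphonium by angelate inverts C8 to the required 8R; the acid is never activated at its carbonyl, so the Z‑geometry is kept.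

Step 16
Reactants: 30 bis‑silyl ether
Product: 31 the C1 primary alcohol of 30 (5‑hydroxypentyl side chain; TBDPS retained)
Conditions: CSA (0.2 equiv), MeOH/CH2Cl2 (1:1), 0 °C
Reagents that add atoms: none
Why: Acid‑catalysed methanolysis removes a primary TBS ether much faster than a primary TBDPS ether.

Step 17
Reactants: 31 α‑methylene lactone
Product: 32 the 11,13‑dihydro‑13‑(dimethylamino) adduct of 31 (oxolane bears 4‑[(dimethylamino)methyl]; C11 epimers)
Conditions: Me2NH (2 M in THF, 3 equiv), THF, 0 °C → rt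
Reagents that add atoms: dimethylamine, CNC
Why: Aza‑Michael addition to the exo‑methylene lactone (far more reactive than the angelate) masks it so the phosphonate anion of step 19 cannot close a six‑membered ring onto C13; the C11 epimers converge later.

Step 18
Reactants: 32 primary alcohol
Product: 33 the C1 aldehyde of 32 (5‑oxopentyl side chain)
Conditions: DMP, CH2Cl2, 0 °C → rt
Reagents that add atoms: none
Why: Dess–Martin oxidation gives the aldehyde under near‑neutral conditions that tolerate the tertiary amine, esters and phosphonate.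

Step 19
Reactants: 33 phosphonate aldehyde
Product: 35 methyl (3aS,4R,6E,10R,11aR)‑10‑{[(TBDPS)oxy]methyl}‑3‑[(dimethylamino)methyl]‑4‑{[(2Z)‑2‑methylbut‑2‑enoyl]oxy}‑2‑oxo‑2,3,3a,4,5,8,9,10,11,11a‑decahydrocyclodeca[b]furan‑6‑carboxylate (C3 epimers), via lithium phosphonoenolate 34 (not isolated)
Conditions: LiCl, DBU, MeCN (1 mM, syringe‑pump addition), rt
Reagents that add atoms: none
Why: Intramolecular Horner–Wadsworth–Emmons (Masamune–Roush) under high dilution: the only unstrained ring geometry (C2 and C9 cis) is also the normal HWE outcome (CO2Me trans to C2, i.e. E).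

Step 20
Reactants: 35 silyl‑protected macrocycle
Product: 36 methyl (3aS,4R,6E,10R,11aR)‑3‑[(dimethylamino)methyl]‑10‑(hydroxymethyl)‑4‑{[(2Z)‑2‑methylbut‑2‑enoyl]oxy}‑2‑oxo‑2,3,3a,4,5,8,9,10,11,11a‑decahydrocyclodeca[b]furan‑6‑carboxylate (C3 epimers)
Conditions: HF·pyridine, pyridine, THF, 0 °C → rt
Reagents that add atoms: none
Why: Buffered fluoride desilylation frees the C15 alcohol without acyl migration or ester cleavage.

Step 21
Reactants: 36 amine‑masked lactone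
Product: 38 methyl (3aS,4R,6E,10R,11aR)‑10‑(hydroxymethyl)‑3‑methylidene‑4‑{[(2Z)‑2‑methylbut‑2‑enoyl]oxy}‑2‑oxo‑2,3,3a,4,5,8,9,10,11,11a‑decahydrocyclodeca[b]furan‑6‑carboxylate (target), via trimethylammonium iodide 37 (not isolated)
Conditions: MeI, MeOH, rt; then aq NaHCO3, rt
Reagents that add atoms: none
Why: N‑quaternisation followed by mild‑base E1cB (Hofmann‑type) elimination of trimethylamine regenerates the exo‑methylene lactone, removing the C11 stereocentre.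

## Compound list

1 | pentane‑1,5‑diol | OCCCCCO | starting material
2 | 5‑[(TBS)oxy]pentan‑1‑ol | OCCCCCO[Si](C)(C)C(C)(C)C | intermediate
3 | 5‑[(TBS)oxy]pentanal | O=CCCCCO[Si](C)(C)C(C)(C)C | intermediate
4 | 5‑[(TBS)oxy]pentanoic acid | OC(=O)CCCCO[Si](C)(C)C(C)(C)C | intermediate
5 | (4S)‑4‑benzyl‑1,3‑oxazolidin‑2‑one | O=C1N[C@@H](Cc2ccccc2)CO1 | starting material
6 | 5‑[(TBS)oxy]pentanoic pivalic anhydride | CC(C)(C)C(=O)OC(=O)CCCCO[Si](C)(C)C(C)(C)C | intermediate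
7 | (4S)‑4‑benzyl‑3‑{5‑[(TBS)oxy]pentanoyl}‑1,3‑oxazolidin‑2‑one | O=C1OC[C@H](Cc2ccccc2)N1C(=O)CCCCO[Si](C)(C)C(C)(C)C | intermediate
8 | allyl iodide | C=CCI | starting material
9 | sodium (Z)‑enolate of 7 | [Na+].[O-]/C(=C\CCCO[Si](C)(C)C(C)(C)C)N1[C@@H](Cc2ccccc2)COC1=O | intermediate
10 | (4S)‑4‑benzyl‑3‑[(2R)‑2‑{3‑[(TBS)oxy]propyl}pent‑4‑enoyl]‑1,3‑oxazolidin‑2‑one | O=C1OC[C@H](Cc2ccccc2)N1C(=O)[C@@H](CC=C)CCCO[Si](C)(C)C(C)(C)C | intermediate
11 | (2R)‑2‑{3‑[(TBS)oxy]propyl}pent‑4‑en‑1‑ol | OC[C@@H](CC=C)CCCO[Si](C)(C)C(C)(C)C | intermediate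
12 | (4R)‑4‑{[(TBDPS)oxy]methyl}‑7‑[(TBS)oxy]hept‑1‑ene | CC(C)(C)[Si](OC[C@@H](CC=C)CCCO[Si](C)(C)C(C)(C)C)(c1ccccc1)c1ccccc1 | intermediate
13 | 2‑[(2R)‑2‑{[(TBDPS)oxy]methyl}‑5‑[(TBS)oxy]pentyl]oxirane (oxirane epimers) | CC(C)(C)[Si](OC[C@@H](CC1CO1)CCCO[Si](C)(C)C(C)(C)C)(c1ccccc1)c1ccccc1 | intermediate
14 | (2R)‑2‑[(2R)‑2‑{[(TBDPS)oxy]methyl}‑5‑[(TBS)oxy]pentyl]oxirane | CC(C)(C)[Si](OC[C@@H](C[C@@H]1CO1)CCCO[Si](C)(C)C(C)(C)C)(c1ccccc1)c1ccccc1 | intermediate
15 | dimethyl[(3R,5R)‑5‑{[(TBDPS)oxy]methyl}‑3‑oxido‑8‑[(TBS)oxy]octyl]sulfonium (betaine) | C[S+](C)CC[C@H]([O-])C[C@H](CO[Si](c1ccccc1)(c1ccccc1)C(C)(C)C)CCCO[Si](C)(C)C(C)(C)C | intermediate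
16 | (3R,5R)‑5‑{[(TBDPS)oxy]methyl}‑8‑[(TBS)oxy]oct‑1‑en‑3‑ol | C=C[C@H](O)C[C@H](CO[Si](c1ccccc1)(c1ccccc1)C(C)(C)C)CCCO[Si](C)(C)C(C)(C)C | intermediate
17 | 2‑(bromomethyl)acrylic acid | C=C(CBr)C(=O)O | starting material
18 | (3R,5R)‑5‑{[(TBDPS)oxy]methyl}‑8‑[(TBS)oxy]oct‑1‑en‑3‑yl 2‑(bromomethyl)prop‑2‑enoate | C=C(CBr)C(=O)O[C@@H](C=C)C[C@H](CO[Si](c1ccccc1)(c1ccccc1)C(C)(C)C)CCCO[Si](C)(C)C(C)(C)C | intermediate
19 | (5R)‑3‑(bromomethyl)‑5‑[(2R)‑2‑{[(TBDPS)oxy]methyl}‑5‑[(TBS)oxy]pentyl]furan‑2(5H)‑one | BrCC1=C[C@@H](C[C@H](CO[Si](c2ccccc2)(c2ccccc2)C(C)(C)C)CCCO[Si](C)(C)C(C)(C)C)OC1=O | intermediate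
20 | trimethyl phosphonoacetate | COC(=O)CP(=O)(OC)OC | starting material
21 | allyl bromide | C=CCBr | starting material
22 | sodium enolate of trimethyl phosphonoacetate | [Na+].COC([O-])=CP(=O)(OC)OC | intermediate
23 | methyl 2‑(dimethoxyphosphoryl)pent‑4‑enoate | C=CCC(C(=O)OC)P(=O)(OC)OC | intermediate
24 | methyl 2‑(dimethoxyphosphoryl)‑3‑(1,2,4‑trioxolan‑3‑yl)propanoate | COC(=O)C(CC1OCOO1)P(=O)(OC)OC | intermediate
25 | methyl 2‑(dimethoxyphosphoryl)‑4‑oxobutanoate | O=CCC(C(=O)OC)P(=O)(OC)OC | intermediate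
26 | allylzinc bromide from 19 | Br[Zn]CC1=C[C@@H](C[C@H](CO[Si](c2ccccc2)(c2ccccc2)C(C)(C)C)CCCO[Si](C)(C)C(C)(C)C)OC1=O | intermediate
27 | Barbier alcohol (6R,7R,8S; 8‑OH; C10 epimers) | C=C1C(=O)O[C@H](C[C@H](CO[Si](c2ccccc2)(c2ccccc2)C(C)(C)C)CCCO[Si](C)(C)C(C)(C)C)[C@H]1[C@@H](O)CC(C(=O)OC)P(=O)(OC)OC | intermediate
28 | angelic acid | C/C=C(/C)C(=O)O | starting material
29 | C8 oxytriphenylphosphonium angelate of 27 | C=C1C(=O)O[C@H](C[C@H](CO[Si](c2ccccc2)(c2ccccc2)C(C)(C)C)CCCO[Si](C)(C)C(C)(C)C)[C@H]1[C@@H](O[P+](c3ccccc3)(c3ccccc3)c3ccccc3)CC(C(=O)OC)P(=O)(OC)OC.C/C=C(/C)C(=O)[O-] | intermediate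
30 | 8R angelate (6R,7S,8R; C1‑OTBS; C15‑OTBDPS) | C=C1C(=O)O[C@H](C[C@H](CO[Si](c2ccccc2)(c2ccccc2)C(C)(C)C)CCCO[Si](C)(C)C(C)(C)C)[C@H]1[C@H](OC(=O)/C(C)=C\C)CC(C(=O)OC)P(=O)(OC)OC | intermediate
31 | C1 alcohol of 30 | C=C1C(=O)O[C@H](C[C@H](CO[Si](c2ccccc2)(c2ccccc2)C(C)(C)C)CCCO)[C@H]1[C@H](OC(=O)/C(C)=C\C)CC(C(=O)OC)P(=O)(OC)OC | intermediate
32 | dimethylamine adduct of 31 (C11 epimers) | CN(C)CC1C(=O)O[C@H](C[C@H](CO[Si](c2ccccc2)(c2ccccc2)C(C)(C)C)CCCO)[C@H]1[C@H](OC(=O)/C(C)=C\C)CC(C(=O)OC)P(=O)(OC)OC | intermediate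
33 | C1 aldehyde of 32 | CN(C)CC1C(=O)O[C@H](C[C@H](CO[Si](c2ccccc2)(c2ccccc2)C(C)(C)C)CCC=O)[C@H]1[C@H](OC(=O)/C(C)=C\C)CC(C(=O)OC)P(=O)(OC)OC | intermediate
34 | lithium phosphonoenolate of 33 | CN(C)CC1C(=O)O[C@H](C[C@H](CO[Si](c2ccccc2)(c2ccccc2)C(C)(C)C)CCC=O)[C@H]1[C@H](OC(=O)/C(C)=C\C)CC(=C([O-])OC)P(=O)(OC)OC.[Li+] | intermediate
35 | amine‑masked, C15‑OTBDPS macrocycle | CN(C)CC1C(=O)O[C@@H]2C[C@H](CO[Si](c3ccccc3)(c3ccccc3)C(C)(C)C)CC/C=C(/C(=O)OC)C[C@@H](OC(=O)/C(C)=C\C)[C@@H]12 | intermediate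
36 | amine‑masked macrocycle with free C15‑OH | CN(C)CC1C(=O)O[C@@H]2C[C@H](CO)CC/C=C(/C(=O)OC)C[C@@H](OC(=O)/C(C)=C\C)[C@@H]12 | intermediate
37 | trimethylammonium iodide of 36 | C[N+](C)(C)CC1C(=O)O[C@@H]2C[C@H](CO)CC/C=C(/C(=O)OC)C[C@@H](OC(=O)/C(C)=C\C)[C@@H]12.[I-] | intermediate
38 | methyl (3aS,4R,6E,10R,11aR)‑10‑(hydroxymethyl)‑3‑methylidene‑4‑{[(2Z)‑2‑methylbut‑2‑enoyl]oxy}‑2‑oxo‑2,3,3a,4,5,8,9,10,11,11a‑decahydrocyclodeca[b]furan‑6‑carboxylate | C=C1C(=O)O[C@@H]2C[C@H](CO)CC/C=C(/C(=O)OC)C[C@@H](OC(=O)/C(C)=C\C)[C@@H]12 | target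

## Step count and risks

Total steps: 21. Longest linear sequence: 19 (steps 1–11, then 14–21); the aldehyde branch is steps 12–13.

The three steps most likely to fail:

**Step 19 (ten‑membered ring by intramolecular HWE; dimerisation is the main danger).** Fallback by ring‑closing metathesis, setting out from 32 and returning at 35. Alcohol 32 is treated with aqueous formaldehyde and K2CO3 (intermolecular HWE of the phosphonoacetate) to give the α‑substituted acrylate alcohol F1. Dess–Martin oxidation gives the aldehyde F2. Wittig methylenation with Ph3P=CH2 (THF, −78 → 0 °C) gives the terminal diene F3. RCM (Hoveyda–Grubbs II, 1.1 equiv CSA to protonate the amine, toluene, 80 °C, 1 mM) closes C1=C10 with loss of ethylene and delivers 35.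

**Step 15 (Mitsunobu inversion at the hindered C8 carbinol; elimination or retention possible).** Fallback by oxidation, reduction and retentive acylation, setting out from 27 and returning at 30. Pyridine‑buffered Dess–Martin oxidation of 27 gives the C8 ketone F4, which is used crude because C7–H is isomerisation‑prone. Reagent‑controlled CBS reduction (the Me‑CBS antipode that delivers the 8R carbinol, expected to be (S)‑Me‑CBS, with catecholborane, toluene, −78 °C) gives the 8R alcohol F5. Acylation with the mixed anhydride of angelic acid 28 and 2,4,6‑trichlorobenzoyl chloride (Et3N, toluene, 75 °C, no DMAP) proceeds with retention to 30. The same acylation would be used directly if the Barbier step happened to deliver the 8R alcohol F5.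

**Step 11 (RCM of the bromomethyl acrylate; the allylic bromide may kill the catalyst or the preceding esterification may suffer).** Fallback without metathesis, setting out from epoxide 14 and returning at 19. Epoxide 14 is opened at its terminal carbon by the sodium salt of trimethyl phosphonoacetate 20 (NaH, toluene, 90 °C); the alkoxide lactonises in situ to the α‑phosphono lactone F6. HWE with paraformaldehyde and K2CO3 (THF) gives the 5‑substituted α‑methylene‑γ‑butyrolactone F7. Wohl–Ziegler bromination with allylic transposition (NBS, cat. AIBN, PhCF3, 80 °C) gives 19.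

## Further compounds

F1 | step 19 | acrylate alcohol: 32 with C10 as C(=CH2)CO2Me in place of the phosphonate | CN(C)CC1C(=O)O[C@H](C[C@H](CO[Si](c2ccccc2)(c2ccccc2)C(C)(C)C)CCCO)[C@H]1[C@H](OC(=O)/C(C)=C\C)CC(=C)C(=O)OC
F2 | step 19 | C1 aldehyde of F1 | CN(C)CC1C(=O)O[C@H](C[C@H](CO[Si](c2ccccc2)(c2ccccc2)C(C)(C)C)CCC=O)[C@H]1[C@H](OC(=O)/C(C)=C\C)CC(=C)C(=O)OC
F3 | step 19 | terminal alkene from F2 (RCM diene) | CN(C)CC1C(=O)O[C@H](C[C@H](CO[Si](c2ccccc2)(c2ccccc2)C(C)(C)C)CCC=C)[C@H]1[C@H](OC(=O)/C(C)=C\C)CC(=C)C(=O)OC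
F4 | step 15 | C8 ketone from 27 | C=C1C(=O)O[C@H](C[C@H](CO[Si](c2ccccc2)(c2ccccc2)C(C)(C)C)CCCO[Si](C)(C)C(C)(C)C)[C@H]1C(=O)CC(C(=O)OC)P(=O)(OC)OC
F5 | step 15 | 8R alcohol (C8 epimer of 27) | C=C1C(=O)O[C@H](C[C@H](CO[Si](c2ccccc2)(c2ccccc2)C(C)(C)C)CCCO[Si](C)(C)C(C)(C)C)[C@H]1[C@H](O)CC(C(=O)OC)P(=O)(OC)OC
F6 | step 11 | dimethyl [(5R)‑5‑[(2R)‑2‑{[(TBDPS)oxy]methyl}‑5‑[(TBS)oxy]pentyl]‑2‑oxooxolan‑3‑yl]phosphonate (C3 epimers) | COP(=O)(OC)C1C[C@@H](C[C@H](CO[Si](c2ccccc2)(c2ccccc2)C(C)(C)C)CCCO[Si](C)(C)C(C)(C)C)OC1=O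
F7 | step 11 | (5R)‑5‑[(2R)‑2‑{[(TBDPS)oxy]methyl}‑5‑[(TBS)oxy]pentyl]‑3‑methylideneoxolan‑2‑one | C=C1C[C@@H](C[C@H](CO[Si](c2ccccc2)(c2ccccc2)C(C)(C)C)CCCO[Si](C)(C)C(C)(C)C)OC1=O
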